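## Retrosyn­thetic overview

1. The C5 formyl group is introduced last, by ortho-formylation of (R)-δ-tocotrienol; C5 stays C–H until then because a carbonyl peri to C4 would trap the methide carbon of the key step.
2. The dihydropyran ring is cut across C4–C3 and O1–C2 in one retro-[4+2]: an o-quinone methide (O1=C8a–C4a=C4H2) from a 2-(hydroxymethyl)phenol, plus the terminal olefin C3=C2 of an all-(E) C19 tetraene. A chiral Brønsted acid sets C2.
3. Enabling feature: O1 and C4 are ortho substituents of the benzene ring (on C8a and C4a), and C2 is fully substituted (CH3 and chain) next to an unsubstituted C3H2. The olefin is therefore polarity-matched, the least hindered of the four olefins, and prochiral.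
4. The arene piece comes from methylhydroquinone (O6 silylation, ortho-formylation, reduction); the tetraene from (2E,6E)-farnesyl bromide and methallylmagnesium chloride.
5. Ring order: the benzene ring is bought; the dihydropyran ring is the only ring formed, in step 5.

Key step: step 5

Remark: chroman numbering (O1, C2 … C8a) is used for atom names. The sense of induction of the chiral acid in step 5 cannot be assigned in advance; the catalyst antipode that delivers the (2R)-chroman is taken, as found with a simple 2-methylalk-1-ene.

## Route

Step 1
Reactants: 1 methylhydroquinone (2-methylbenzene-1,4-diol)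
Product: 2 4-[(tert-butyldimethylsilyl)oxy]-2-methylphenol
Conditions: TBSCl (0.95 equiv), imidazole, DMF, −20 → 0 °C
Reagents that add atoms: tert-butyldimethylsilyl chloride, CC(C)(C)[Si](C)(C)Cl
Why: Site-selective silyl ether formation, in which the hydroxyl without an ortho substituent is the less hindered one and should be silylated first, the regioisomer and the bis-ether being removable by chromatography.

Step 2
Reactants: 2 4-[(tert-butyldimethylsilyl)oxy]-2-methylphenol
Product: 3 5-[(tert-butyldimethylsilyl)oxy]-2-hydroxy-3-methylbenzaldehyde
Conditions: MgCl2, Et3N, (CH2O)n, THF, reflux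
Reagents that add atoms: paraformaldehyde (as formaldehyde), C=O
Why: Casnati–Skattebøl ortho-formylation of the magnesium phenoxide, which can only attack the single free ortho position of the free phenol, paraformaldehyde serving as C1 source and hydride acceptor while the aryl silyl ether is inert to MgCl2/Et3N.

Step 3
Reactants: 3 5-[(tert-butyldimethylsilyl)oxy]-2-hydroxy-3-methylbenzaldehyde
Product: 4 4-[(tert-butyldimethylsilyl)oxy]-2-(hydroxymethyl)-6-methylphenol
Conditions: NaBH4, THF/EtOH, 0 °C
Reagents that add atoms: none
Why: Chemoselective hydride reduction of the aldehyde (NaBH4) should give the salicyl alcohol that serves as o-quinone methide precursor, the aryl silyl ether surviving the short, cold reduction.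

Step 4
Reactants: 5 (2E,6E)-farnesyl bromide; 6 (2-methylallyl)magnesium chloride
Product: 7 (5E,9E)-2,6,10,14-tetramethylpentadeca-1,5,9,13-tetraene
Conditions: THF, −20 °C → rt, 5 added to 6 (1.5 equiv), no copper salt
Reagents that add atoms: none
Why: Uncatalysed allyl–allyl coupling (SN2 displacement of the primary allylic bromide by the symmetrical allylic Grignard reagent) should join C1 of the farnesyl unit to the methallyl CH2 with the (E)-olefins untouched, attack at the hindered tertiary carbon being disfavoured without copper.

Step 5
Reactants: 4 4-[(tert-butyldimethylsilyl)oxy]-2-(hydroxymethyl)-6-methylphenol; 7 (5E,9E)-2,6,10,14-tetramethylpentadeca-1,5,9,13-tetraene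
Product: 9 tert-butyl{[(2R)-2,8-dimethyl-2-[(3E,7E)-4,8,12-trimethyltrideca-3,7,11-trien-1-yl]-3,4-dihydro-2H-chromen-6-yl]oxy}dimethylsilane, via o-quinone methide 8 (not isolated)
Conditions: chiral imidodiphosphorimidate (IDPi) Brønsted acid of the type (ArO)2P(=NSO2CF3)–NH–P(=NSO2CF3)(OAr)2 built from two 3,3'-diaryl-1,1'-bi-2-naphthol units (5 mol%), 5 Å molecular sieves, cyclohexane/CHCl3, −20 °C → rt, slow addition of 4 to 7 (1.5 equiv)
Reagents that add atoms: none
Why: Proposed new method: the confined chiral Brønsted acid should dehydrate 4 to o-quinone methide 8, which stays hydrogen-bonded to the chiral anion and is taken up by the single 1,1-disubstituted olefin of 7 in an asynchronous, inverse-electron-demand oxa-[4+2] cycloaddition in which the unhindered CH2 terminus bonds to the methide carbon (C4–C3) while charge builds at the tertiary carbon, which the carbonyl oxygen then closes (O1–C2). The closest known reaction types are the chiral phosphoric acid and imidodiphosphate catalysed [4+2] cycloadditions of o-quinone methides made in situ from 2-(hydroxymethyl)phenols with styrenes and enol ethers, their intramolecular variant with unactivated alkenes, and the uncatalysed thermal o-quinone methide/terpene cycloaddition; the intermolecular asymmetric capture of an aliphatic 1,1-disubstituted alkene is the new element. The dihydropyran ring is closed by the [4+2] cycloaddition itself (in the stepwise limit by Markovnikov capture of the tertiary cation by the phenolic oxygen). The C2 stereocentre is set by the catalyst, whose pocket must tell the methyl group from the long chain on the prochiral olefin carbon and thereby fix the olefin face that meets the planar o-quinone methide. The step needs chemoselectivity for the terminal olefin over the three trisubstituted ones, secured by its unsubstituted CH2 terminus and by the confined pocket, and Markovnikov regiochemistry, secured by the tertiary C2; with C5 and C7 as C–H there is no neighbouring carbonyl to trap the methide carbon, and the silyl ether on O6 blocks tautomerisation of 8 to a p-quinone.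

Step 6
Reactants: 9 tert-butyl{[(2R)-2,8-dimethyl-2-[(3E,7E)-4,8,12-trimethyltrideca-3,7,11-trien-1-yl]-3,4-dihydro-2H-chromen-6-yl]oxy}dimethylsilane
Product: 10 (R)-δ-tocotrienol, (2R)-2,8-dimethyl-2-[(3E,7E)-4,8,12-trimethyltrideca-3,7,11-trien-1-yl]-3,4-dihydro-2H-chromen-6-ol
Conditions: Bu4NF, AcOH, THF, 0 °C, under argon
Reagents that add atoms: none
Why: Fluoride-induced desilylation of the aryl silyl ether, buffered with acetic acid so that the oxidation-prone chromanol is not left as its phenoxide, should leave the C2 stereocentre and the skipped triene untouched.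

Step 7
Reactants: 10 (R)-δ-tocotrienol
Product: 11 (2R)-6-hydroxy-2,8-dimethyl-2-[(3E,7E)-4,8,12-trimethyltrideca-3,7,11-trien-1-yl]-3,4-dihydro-2H-chromene-5-carbaldehyde (target)
Conditions: MgCl2, Et3N, (CH2O)n, THF, reflux, under argon; dilute aq. HCl work-up
Reagents that add atoms: paraformaldehyde (as formaldehyde), C=O
Why: Casnati–Skattebøl ortho-formylation, in which the ortho position on the ring-fusion side (C5) should be favoured over C7 by the bond fixation that the fused dihydropyran ring imposes (the Mills–Nixon-type preference known for electrophilic substitution of δ-tocols), the salicylaldehyde formed being deactivated towards a second formylation and no stereocentre being touched.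

## Compound list

1 | methylhydroquinone (2-methylbenzene-1,4-diol) | Cc1cc(O)ccc1O | starting material
2 | 4-[(tert-butyldimethylsilyl)oxy]-2-methylphenol | Cc1cc(O[Si](C)(C)C(C)(C)C)ccc1O | intermediate
3 | 5-[(tert-butyldimethylsilyl)oxy]-2-hydroxy-3-methylbenzaldehyde | Cc1cc(O[Si](C)(C)C(C)(C)C)cc(C=O)c1O | intermediate
4 | 4-[(tert-butyldimethylsilyl)oxy]-2-(hydroxymethyl)-6-methylphenol | Cc1cc(O[Si](C)(C)C(C)(C)C)cc(CO)c1O | intermediate
5 | (2E,6E)-farnesyl bromide, (2E,6E)-1-bromo-3,7,11-trimethyldodeca-2,6,10-triene | CC(C)=CCC/C(C)=C/CC/C(C)=C/CBr | starting material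
6 | (2-methylallyl)magnesium chloride | CC(=C)C[Mg]Cl | starting material
7 | (5E,9E)-2,6,10,14-tetramethylpentadeca-1,5,9,13-tetraene | CC(C)=CCC/C(C)=C/CC/C(C)=C/CCC(C)=C | intermediate
8 | o-quinone methide, 4-[(tert-butyldimethylsilyl)oxy]-2-methyl-6-methylidenecyclohexa-2,4-dien-1-one | C=C1C=C(O[Si](C)(C)C(C)(C)C)C=C(C)C1=O | intermediate (not isolated)
9 | tert-butyl{[(2R)-2,8-dimethyl-2-[(3E,7E)-4,8,12-trimethyltrideca-3,7,11-trien-1-yl]-3,4-dihydro-2H-chromen-6-yl]oxy}dimethylsilane | CC(C)=CCC/C(C)=C/CC/C(C)=C/CC[C@]1(C)CCc2cc(O[Si](C)(C)C(C)(C)C)cc(C)c2O1 | intermediate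
10 | (R)-δ-tocotrienol, (2R)-2,8-dimethyl-2-[(3E,7E)-4,8,12-trimethyltrideca-3,7,11-trien-1-yl]-3,4-dihydro-2H-chromen-6-ol | CC(C)=CCC/C(C)=C/CC/C(C)=C/CC[C@]1(C)CCc2cc(O)cc(C)c2O1 | intermediate
11 | (2R)-6-hydroxy-2,8-dimethyl-2-[(3E,7E)-4,8,12-trimethyltrideca-3,7,11-trien-1-yl]-3,4-dihydro-2H-chromene-5-carbaldehyde | CC(C)=CCC/C(C)=C/CC/C(C)=C/CC[C@]1(C)CCc2c(C=O)c(O)cc(C)c2O1 | target

## Step count and risks

Total step count: 7. Longest linear sequence: 6 steps (steps 1, 2, 3, 5, 6, 7).

Steps most likely to fail:

**Step 5 (proposed new method).** The chiral pocket may discriminate poorly between the methyl group and the chain (low enantiofacial selectivity). The o-quinone methide may oligomerise or alkylate the electron-rich product faster than it is captured by an unactivated olefin. The acid may also engage the trisubstituted olefins.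
Fallback, from 4 and 7 back to 9: catalyst control is given up. 4 is heated with an excess of 7 without catalyst (o-xylene, about 150 °C, sealed vessel), which is the known thermal dehydration to 8 and uncatalysed o-quinone methide/alkene [4+2] cycloaddition. This should give the racemic silyl ether F1. The enantiomers are then separated by preparative HPLC on a cellulose tris(3,5-dimethylphenylcarbamate) phase, a separation type known for 2-epimeric tocols. The (2S)-enantiomer F2 is set aside and the (2R)-enantiomer is 9.

**Step 7.** Attack may be divided between C5 and C7 (poor regioselectivity), and the free chromanol may be oxidised during prolonged basic heating.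
Fallback, from 10 back to 11: the carbon is delivered through a cyclic boronate and oxidised in a separate, mild step. 10 is heated with PhB(OH)2, (CH2O)n and catalytic propionic acid in toluene with removal of water. This templated ortho-hydroxymethylation, a sigmatropic-type delivery that follows bond fixation towards C5, should give the cyclic phenylboronate F3, from which a C7 isomer can be removed. Exchange with propane-1,3-diol should free 5-(hydroxymethyl)-δ-tocotrienol F4. Oxidation of the salicyl alcohol with MnO2 in CH2Cl2 should then give 11.

**Step 4.** Part of the Grignard reagent may attack the tertiary allylic carbon (SN2' coupling) or cause halogen–metal exchange and homocoupling, giving hydrocarbon isomers that are hard to separate.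
Fallback, from 5 back to 7: the C–C bond is made with a stabilised enolate and the olefin by olefination. 5 alkylates the sodium enolate of ethyl acetoacetate (NaOEt, EtOH) to give the keto ester ethyl (4E,8E)-2-acetyl-5,9,13-trimethyltetradeca-4,8,12-trienoate F5. Saponification and decarboxylation (aq. NaOH, then acid, warm) should give (5E,9E)-farnesylacetone F6. Wittig methylenation (Ph3P=CH2 from Ph3PCH3Br and KOtBu, THF) should give 7.

## Further compounds

F1 | step 5 | racemic tert-butyl{[2,8-dimethyl-2-[(3E,7E)-4,8,12-trimethyltrideca-3,7,11-trien-1-yl]-3,4-dihydro-2H-chromen-6-yl]oxy}dimethylsilane | CC(C)=CCC/C(C)=C/CC/C(C)=C/CCC1(C)CCc2cc(O[Si](C)(C)C(C)(C)C)cc(C)c2O1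
F2 | step 5 | tert-butyl{[(2S)-2,8-dimethyl-2-[(3E,7E)-4,8,12-trimethyltrideca-3,7,11-trien-1-yl]-3,4-dihydro-2H-chromen-6-yl]oxy}dimethylsilane | CC(C)=CCC/C(C)=C/CC/C(C)=C/CC[C@@]1(C)CCc2cc(O[Si](C)(C)C(C)(C)C)cc(C)c2O1
F3 | step 7 | cyclic phenylboronate of 5-(hydroxymethyl)-δ-tocotrienol (2-phenyl-4H-1,3,2-dioxaborin ring fused across O6 and C5) | CC(C)=CCC/C(C)=C/CC/C(C)=C/CC[C@]1(C)CCc2c3c(cc(C)c2O1)OB(c2ccccc2)OC3
F4 | step 7 | 5-(hydroxymethyl)-δ-tocotrienol, (2R)-5-(hydroxymethyl)-2,8-dimethyl-2-[(3E,7E)-4,8,12-trimethyltrideca-3,7,11-trien-1-yl]-3,4-dihydro-2H-chromen-6-ol | CC(C)=CCC/C(C)=C/CC/C(C)=C/CC[C@]1(C)CCc2c(CO)c(O)cc(C)c2O1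
F5 | step 4 | ethyl (4E,8E)-2-acetyl-5,9,13-trimethyltetradeca-4,8,12-trienoate | CCOC(=O)C(C/C=C(\C)CC/C=C(\C)CCC=C(C)C)C(C)=O
F6 | step 4 | (5E,9E)-farnesylacetone, (5E,9E)-6,10,14-trimethylpentadeca-5,9,13-trien-2-one | CC(=O)CC/C=C(\C)CC/C=C(\C)CCC=C(C)C
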